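We ask what has stopped this flask by 20 h and how its substrate is then shared, and we test the opposite outcome, in which the substrate is consumed before the partner.

substrate 1.0 M; partner 1.20 M; free catalyst 1.0 mM; time 20 h

    catalyst intermediate C ⇌ free catalyst + target (K1 = 0.697 M, k1 = 191 min⁻¹)
    partner + target → over-reaction product (k2 = 0.682 M⁻¹ min⁻¹)
    catalyst intermediate A → catalyst intermediate B (k3 = 1620 min⁻¹)
    partner + free catalyst → catalyst intermediate A (k4 = 291 M⁻¹ min⁻¹)
    substrate + catalyst intermediate B → catalyst intermediate C (k5 = 3370 M⁻¹ min⁻¹)

1. the state of affairs at 20 h: stopped, and by what, or still going (forward and back rates have come level / the partner has run out first / all of the substrate has reacted / it is still moving / no working catalyst is left)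
2. target at 20 h, in percent of the substrate charged
3. over-reaction product at 20 h, in percent of the substrate charged

Each catalyst turn takes one partner and gives one target, and each over-reaction takes one partner and one target. Setting aside the millimolar amounts held on the catalyst, the partner spent equals the substrate converted plus the over-reaction product. With charges a of substrate and b of partner, consuming all the substrate first allows b − a of over-reaction product, so the target must reach

N = 2a − b = 0.800 M.

Can it? Let p be the partner, T the target and c the catalyst charged, with kp and ko the constants 291 M⁻¹ min⁻¹ and 0.682 M⁻¹ min⁻¹ of the partner's two steps and K the constant 0.697 M. Turnover runs at no more than kp·p·c/(1 + T/K), the free catalyst being shared with catalyst intermediate C, while over-reaction runs at ko·p·T. The partner p cancels, so we define the target ceiling, the target at which these two rates are level: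

T(1 + T/K) = kp·c/ko = 0.427 M, so T = 0.299 M.

Since the need stands 2.68 times the ceiling, we expect the partner to be the limiting reagent. If the target ends at P, over-reaction product is (b − P)/2 and the substrate left is a − (b + P)/2, so with P under the ceiling at least 0.251 M of substrate stays.

The forecast says the partner has run out first, with target 22.6% and over-reaction product 48.7%, arguing that “Each turnover uses one partner, and each over-reaction uses another.” We give bounds where it gives points. A run showing this flask's target past 0.800 M would overturn its ending.

The simulation's verdict on this flask at 20 h is that the partner has run out first, with the partner already at 0% of its charge by 2.00 h, target 22.6% and over-reaction product 48.7%, while 29% of the substrate remains. In a neighbouring flask charged with 0.0025 M of free catalyst, the same reckoning gives a ceiling of 0.582 M, still under the need, and at least 0.109 M of substrate left. The run of that neighbouring flask ends with partner at 0%, target 40.0%, over-reaction product 39.9% and substrate 20%.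

All constants were chosen freely; the result is computed.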